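## Analysis of the target

Target 23 joins three oxygenated arenes through two oxygen heterocycles. A 2,6‑diaryl‑3,7‑dioxabicyclo[3.3.0]octane (furofuran; ring A = C1, C2, O3, C4, C5; ring B = C5, C6, O7, C8, C1) carries the syringyl ring at C6. Its C2 is bonded to C5 of a 2‑aryl‑3‑hydroxymethyl‑7‑methoxy‑2,3‑dihydrobenzofuran, which bears the guaiacyl ring at benzofuran C2. There are six stereocentres. Furofuran C1, C2, C5 and C6 are (1R,2S,5R,6S), which means a cis ring fusion with both aryl groups on the convex face. Benzofuran C2 and C3 are (2S,3S), which places the aryl and hydroxymethyl groups cis, the less stable arrangement. The two arrays are separated by the central benzene ring, so neither can relay configuration to the other and each needs its own source of absolute configuration. All three benzylic C–O bonds (furofuran C2–O3 and C6–O7, benzofuran C2–O1) sit para to an oxygenated arene. They ionise under acid, and once a para‑phenol is free they can open under base through a quinone methide; either path would epimerise the molecule, and in the benzofuran it would drain the cis isomer to trans. The two free phenols are also oxidation‑prone, and three phenolic oxygens must be told apart during assembly. The feature used here is that the furofuran C1–C5 bond and C6–O7 bond can be formed in one operation from an open‑chain epoxy cinnamyl ether in which only C2 is configured.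

## Retrosynthetic reasoning

**23 to 22.** The two phenols are masked to the end as triisopropylsilyl ethers, so the last step is a buffered fluoride desilylation. Silyl ethers are chosen because their removal needs neither acid nor hydrogenolysis, both of which threaten the benzylic ethers.

**22 to 20 (through 21).** The benzofuran C3–C3a bond is cut. C3a is the carbon that carries bromine in 5‑bromovanillin 1, so it can become an aryllithium. An oxirane placed on the carbon next to the benzylic ether carbon is opened at its internal carbon with inversion. This closes the five‑membered ring, sets C3 stereospecifically and releases the hydroxymethyl group in one step. A stereospecific closure is preferred over any equilibrating ring formation because the cis isomer is the less stable one.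

**20 to 15 and 19.** The benzofuran O1–C2 bond is cut. This is the convergent junction: phenol 15 carries the complete furofuran, and epoxy alcohol 19 carries both future benzofuran stereocentres. A Mitsunobu etherification inverts the carbinol. The erythro epoxy alcohol 19, after inversion at the carbinol and inversion at the oxirane carbon, maps onto the cis (2S,3S) array.

**19 to 18 to 17 and 3, from 16.** The erythro epoxy alcohol is the product of a kinetic resolution of the racemic aryl vinyl carbinol 18 with a titanium–tartrate catalyst of the L‑(+) series. Carbinol 18 comes from silylated vanillin 17 and vinylmagnesium bromide 3.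

**15 to 14.** The central phenol is unmasked selectively. It is carried as a tert‑butyldimethylsilyl ether, which mild base removes while the bulkier triisopropylsilyl ether on the doubly flanked syringyl oxygen stays.

**14 to 11 (key disconnection).** Furofuran C1–C5 and C6–O7 are cut together. Forward, single‑electron opening of the oxirane of 11 gives a radical at C1 that closes ring A onto the cinnamyl alkene. The benzylic C6 position is then oxidised and captured by the oxygen released from the oxirane, closing ring B. Two rings, two skeletal bonds and three stereocentres (C1, C5, C6) are gained from the single stereocentre C2. The cut is made here and not at the aryl–C2 or aryl–C6 bonds because it lets the whole bicycle arise from an ether that is assembled by one O‑alkylation.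

**11 to 5 and 10.** The O3–C4 ether bond is cut. The secondary alcohol of 5 is alkylated with sinapyl bromide 10 under conditions that never generate a free alkoxide, since an alkoxide next to an oxirane would undergo Payne rearrangement.

**5 to 4 to 2 and 3, from 1.** Epoxy alcohol 5 is the erythro product of a kinetic resolution of racemic carbinol 4, this time with the D‑(−) tartrate series. Carbinol 4 comes from silylated 5‑bromovanillin 2 and 3. Compound 1 supplies the full substitution pattern of the central ring: the aldehyde becomes furofuran C2, the methoxy group becomes benzofuran C7–OMe, the phenol becomes O1 and the bromine marks C3a.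

**10 to 9 to 8 to 7, from 6.** Sinapic acid 6 is esterified, silylated, reduced to the allylic alcohol and brominated. The bromide is made last because it is the least stable member of the series.

## Alternatives that were turned down

**Alternative 1: central benzene built last by [2+2+2] cyclotrimerisation.** The disconnection removes three bonds of the central arene (C3a–C7a, C4–C5, C6–C7). Forward, Cp*RuCl(cod) (divalent ruthenium) would combine diyne A2 with ethynylfurofuran A3 to give boronate A1, closing the benzene and the dihydrofuran ring at once.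
- For it: it is the most convergent plan. All six stereocentres are in place before the arene exists, the cis C2/C3 relationship is fixed in an open‑chain precursor, and no strong base or 5‑exo/6‑endo question arises. On convergence and on the safety of the cis array it is stronger than the chosen route.
- Against it: A2 is an alkynyl ether whose oxygen carries a secondary benzylic group and whose alkyne carries boron. Such ynol ethers fragment or rearrange to ketenes on mild heating. The alkyne of A3 must insert with its substituent away from boron, which sterics favour but do not guarantee. A3 still needs the furofuran to be made first and then an ethynyl group installed. After the key step the C–B bond must be oxidised and O‑methylated before three silyl groups are removed.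
- Comparison: the chosen route takes the entire oxygenation pattern of the central ring from 1, uses stable precursors and needs fewer steps.

**Alternative 2: three‑component Michael–aldol on a menthyloxy butenolide.** The disconnection cuts furofuran C1–C2 and C5–C6. Forward, dithiane A6 is lithiated with n‑BuLi and added to the β‑carbon of butenolide A5, and the lactone enolate is trapped by aldehyde A7 to give lactone A4.
- For it: two C–C bonds form in one pot, and the bridgehead configuration comes from a cheap, recoverable auxiliary, not from a resolution with its ceiling of half the material. On throughput and on absolute control of C1 and C5 it is stronger than the chosen route.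
- Against it: A4 has the wrong oxidation level at three carbons (lactone carbonyl, acetal carbon, dithiane carbon). It needs dithiane removal in the presence of electron‑rich arenes, two hydride reductions and a closing acid‑mediated double cyclodehydration. That last step sets C2 and C6 under thermodynamic control through benzylic cations, which is the kind of acid exposure this skeleton tolerates poorly. About six further steps separate A4 from the furofuran.
- Comparison: the chosen step reaches the bicycle redox‑neutrally in one operation at the correct oxidation level.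

**Alternative 3: late carbenoid C–H insertion closing the cis‑dihydrobenzofuran.** The disconnection cuts benzofuran C2–C3. Forward, diazo ester A9 with Rh2(R‑PTTL)4 (divalent rhodium dimer, or its enantiomer) would give cis ester A8 by insertion into the guaiacylmethyl ether C–H bond.
- For it: this reaction type gives cis‑2‑aryl‑dihydrobenzofuran‑3‑carboxylates kinetically, with catalyst control of relative and absolute configuration. It avoids both a Mitsunobu reaction at an ionisable benzylic carbinol and an aryllithium. For this one ring it is stronger than the chosen endgame.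
- Against it: it solves only the last ring, so the furofuran phenol would still be made as in the chosen route. Reaching A9 from 15 needs an arylacetate at the hindered carbon ortho to the phenol oxygen, a diazo transfer and an O‑benzylation, so the endgame is longer. The electrophilic carbene meets three electron‑rich arenes and the benzylic ether C–H bonds of the furofuran. A8 can epimerise at C3 to the trans ester during reduction.
- Comparison: the chosen route has a two‑step endgame from 15 in which both benzofuran centres derive stereospecifically from one epoxy alcohol, and its key step creates the more complex half of the molecule.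

Key step: step 9

## Remarks before the steps

Remark on protecting groups: the central phenol is carried as a tert‑butyldimethylsilyl ether, not as an acetal, because acetal cleavage needs acid that would ionise the dibenzylic ether bonds of the furofuran.

Assumption: the usual sense of the Sharpless kinetic resolution holds for aryl vinyl carbinols (erythro epoxy alcohol from the fast enantiomer). On that basis D‑(−)‑DIPT serves the central fragment and L‑(+)‑DIPT the guaiacyl fragment. Both resolutions are stopped just under half conversion so that the epoxy alcohol is the enriched product.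

## Steps

Step 1
Reactants: 1 5‑bromovanillin (3‑bromo‑4‑hydroxy‑5‑methoxybenzaldehyde)
Product: 2 3‑bromo‑4‑(tert‑butyldimethylsilyloxy)‑5‑methoxybenzaldehyde
Conditions: TBSCl, imidazole, DMF, 0 °C → rt
Reagents that add atoms: tert‑butyldimethylsilyl chloride, CC(C)(C)[Si](C)(C)Cl
Why: Standard silylation of an acidic phenol with a silyl chloride and imidazole; the aldehyde and the aryl bromide are inert.

Step 2
Reactants: 2 3‑bromo‑4‑(tert‑butyldimethylsilyloxy)‑5‑methoxybenzaldehyde; 3 vinylmagnesium bromide
Product: 4 rac‑1‑[3‑bromo‑4‑(tert‑butyldimethylsilyloxy)‑5‑methoxyphenyl]prop‑2‑en‑1‑ol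
Conditions: THF, −78 °C; aq NH4Cl
Reagents that add atoms: none
Why: Grignard 1,2‑addition to an aromatic aldehyde is much faster at −78 °C than attack on the aryl silyl ether or the aryl bromide; the carbinol centre forms racemic and is resolved in step 3.

Step 3
Reactants: 4 rac‑1‑[3‑bromo‑4‑(tert‑butyldimethylsilyloxy)‑5‑methoxyphenyl]prop‑2‑en‑1‑ol
Product: 5 (R)‑[3‑bromo‑4‑(tert‑butyldimethylsilyloxy)‑5‑methoxyphenyl][(2S)‑oxiran‑2‑yl]methanol (erythro)
Conditions: Ti(OiPr)4 (15 mol %), D‑(−)‑DIPT (20 mol %), TBHP (0.45 equiv), 4 Å molecular sieves, CH2Cl2, −20 °C; non‑basic work‑up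
Reagents that add atoms: tert‑butyl hydroperoxide, CC(C)(C)OO
Why: Sharpless kinetic resolution: with D‑(−)‑DIPT the (S)‑enantiomer of 4 should be epoxidised far faster than the (R)‑enantiomer and anti to the carbinol substituent, giving the erythro epoxy alcohol; the carbinol configuration (future furofuran C2) is selected, not created, and is called R in 5 only because the oxirane carbon now outranks the aryl group; the (R)‑alcohol stays behind and is separated.

Step 4
Reactants: 6 sinapic acid ((E)‑3‑(4‑hydroxy‑3,5‑dimethoxyphenyl)prop‑2‑enoic acid)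
Product: 7 methyl (E)‑3‑(4‑hydroxy‑3,5‑dimethoxyphenyl)prop‑2‑enoate
Conditions: MeOH, H2SO4 (cat.), reflux
Reagents that add atoms: methanol, CO
Why: Fischer esterification; the conjugated E‑alkene and the phenol are unaffected.

Step 5
Reactants: 7 methyl (E)‑3‑(4‑hydroxy‑3,5‑dimethoxyphenyl)prop‑2‑enoate
Product: 8 methyl (E)‑3‑[3,5‑dimethoxy‑4‑(triisopropylsilyloxy)phenyl]prop‑2‑enoate
Conditions: TIPSOTf, 2,6‑lutidine, CH2Cl2, 0 °C → rt
Reagents that add atoms: triisopropylsilyl trifluoromethanesulfonate, CC(C)[Si](OS(=O)(=O)C(F)(F)F)(C(C)C)C(C)C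
Why: The silyl triflate is reactive enough to silylate a phenol flanked by two methoxy groups; the resulting hindered ether is the robust phenol mask that must survive to the last step.

Step 6
Reactants: 8 methyl (E)‑3‑[3,5‑dimethoxy‑4‑(triisopropylsilyloxy)phenyl]prop‑2‑enoate
Product: 9 (E)‑3‑[3,5‑dimethoxy‑4‑(triisopropylsilyloxy)phenyl]prop‑2‑en‑1‑ol
Conditions: i‑Bu2AlH (2.2 equiv), CH2Cl2, −78 °C; aq potassium sodium tartrate
Reagents that add atoms: none
Why: 1,2‑Reduction of a cinnamate ester to the allylic alcohol with i‑Bu2AlH, which leaves the alkene and the silyl ether alone.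

Step 7
Reactants: 9 (E)‑3‑[3,5‑dimethoxy‑4‑(triisopropylsilyloxy)phenyl]prop‑2‑en‑1‑ol
Product: 10 (E)‑3‑[3,5‑dimethoxy‑4‑(triisopropylsilyloxy)phenyl]prop‑2‑enyl bromide
Conditions: CBr4, PPh3, CH2Cl2, 0 °C; used at once without chromatography
Reagents that add atoms: tetrabromomethane, BrC(Br)(Br)Br
Why: Appel bromination under neutral conditions; the conjugated primary bromide is the favoured allylic isomer, and immediate use avoids loss through ionisation of this electron‑rich cinnamyl halide.

Step 8
Reactants: 5 (R)‑[3‑bromo‑4‑(tert‑butyldimethylsilyloxy)‑5‑methoxyphenyl][(2S)‑oxiran‑2‑yl]methanol; 10 (E)‑3‑[3,5‑dimethoxy‑4‑(triisopropylsilyloxy)phenyl]prop‑2‑enyl bromide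
Product: 11 (2S)‑2‑[(R)‑[3‑bromo‑4‑(tert‑butyldimethylsilyloxy)‑5‑methoxyphenyl]{[(E)‑3‑[3,5‑dimethoxy‑4‑(triisopropylsilyloxy)phenyl]prop‑2‑enyl]oxy}methyl]oxirane
Conditions: Ag2O, 4 Å molecular sieves, CH2Cl2, dark, 0 °C → rt
Reagents that add atoms: none
Why: Silver‑oxide‑promoted etherification (Purdie conditions) alkylates the alcohol without forming a free alkoxide, so Payne rearrangement of the epoxy alcohol is avoided; the silver‑activated allylic bromide is taken up at its primary terminus with the styrene conjugation kept, and the carbinol C–O bond is not broken, so the C2 configuration is retained.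

Step 9
Reactants: 11 (2S)‑2‑[(R)‑[3‑bromo‑4‑(tert‑butyldimethylsilyloxy)‑5‑methoxyphenyl]{[(E)‑3‑[3,5‑dimethoxy‑4‑(triisopropylsilyloxy)phenyl]prop‑2‑enyl]oxy}methyl]oxirane
Product: 14 (1R,2S,5R,6S)‑2‑[3‑bromo‑4‑(tert‑butyldimethylsilyloxy)‑5‑methoxyphenyl]‑6‑[3,5‑dimethoxy‑4‑(triisopropylsilyloxy)phenyl]‑3,7‑dioxabicyclo[3.3.0]octane, via bis‑titanated tetrahydrofuran 12 (not isolated), via benzylic iodide titanium alkoxide 13 (not isolated)
Conditions: Cp2TiCl2 (2.5 equiv), Zn dust, THF, rt; the resulting Cp2TiCl added dropwise to 11 in THF, rt; then I2 (1.5 equiv), rt → 50 °C; aq NaH2PO4, Na2S2O3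
Reagents that add atoms: none
Why: Cp2TiCl (trivalent titanium) transfers one electron to the oxirane of 11, which opens at the C1–O bond to the secondary β‑titanoxy radical, so the oxirane configuration is erased and only C2 carries stereochemical information. This radical adds 5‑exo‑trig to the near alkene carbon of the cinnamyl ether (C1–C5 bond, ring A), which is favoured because the radical formed at C6 is benzylic and because slow addition keeps the reductant too dilute to intercept the C1 radical first. In the chair‑like transition state the C2 aryl group sits pseudo‑equatorial and therefore trans to the CH2O–titanium arm on C1, while the preference of 1‑substituted hexenyl radicals places that arm cis to the new C5 substituent, as the Beckwith–Houk guidelines predict; this is the relationship needed for a cis ring fusion. The C6 radical is taken up by a second Cp2TiCl as the benzylic tetravalent titanium species 12, and iodine converts it into the benzylic iodide 13. Ionisation of 13, helped by the silyloxy‑dimethoxyphenyl ring, lets the titanium‑bound O7 close ring B in a 5‑exo‑tet sense (C6–O7 bond) with the aryl group on the convex face, which avoids the concave pocket of the cis‑fused bicycle and is also the more stable arrangement. The step belongs to the established titanocene‑mediated radical cyclisation of epoxy allyl ethers to tetrahydrofurans and furofuran lignans. It needs chemoselectivity for the oxirane over the aryl bromide and both silyl ethers, which single‑electron transfer from trivalent titanium provides, and diastereoselection at C1, C5 and C6, which is relayed from C2 as described.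

Step 10
Reactants: 14 (1R,2S,5R,6S)‑2‑[3‑bromo‑4‑(tert‑butyldimethylsilyloxy)‑5‑methoxyphenyl]‑6‑[3,5‑dimethoxy‑4‑(triisopropylsilyloxy)phenyl]‑3,7‑dioxabicyclo[3.3.0]octane
Product: 15 2‑bromo‑4‑{(1R,2S,5R,6S)‑6‑[3,5‑dimethoxy‑4‑(triisopropylsilyloxy)phenyl]‑3,7‑dioxabicyclo[3.3.0]octan‑2‑yl}‑6‑methoxyphenol
Conditions: K2CO3 (1.2 equiv), MeOH/THF, 0 °C; aq NH4Cl
Reagents that add atoms: none
Why: Base‑mediated methanolysis of an aryl silyl ether; the tert‑butyldimethylsilyl group on the more acidic bromophenol should leave far faster than the bulkier triisopropylsilyl group on the doubly ortho‑substituted syringyl oxygen, and the furofuran is stable to mild base.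

Step 11
Reactants: 16 vanillin (4‑hydroxy‑3‑methoxybenzaldehyde)
Product: 17 3‑methoxy‑4‑(triisopropylsilyloxy)benzaldehyde
Conditions: TIPSCl, imidazole, DMF, rt
Reagents that add atoms: triisopropylsilyl chloride, CC(C)[Si](Cl)(C(C)C)C(C)C
Why: Standard phenol silylation; the triisopropylsilyl ether is chosen because it must later withstand t‑BuLi.

Step 12
Reactants: 17 3‑methoxy‑4‑(triisopropylsilyloxy)benzaldehyde; 3 vinylmagnesium bromide
Product: 18 rac‑1‑[3‑methoxy‑4‑(triisopropylsilyloxy)phenyl]prop‑2‑en‑1‑ol
Conditions: THF, −78 °C; aq NH4Cl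
Reagents that add atoms: none
Why: Grignard 1,2‑addition to the aldehyde as in step 2; the racemic carbinol is resolved in step 13.

Step 13
Reactants: 18 rac‑1‑[3‑methoxy‑4‑(triisopropylsilyloxy)phenyl]prop‑2‑en‑1‑ol
Product: 19 (S)‑[3‑methoxy‑4‑(triisopropylsilyloxy)phenyl][(2R)‑oxiran‑2‑yl]methanol (erythro)
Conditions: Ti(OiPr)4 (15 mol %), L‑(+)‑DIPT (20 mol %), TBHP (0.45 equiv), 4 Å molecular sieves, CH2Cl2, −20 °C; non‑basic work‑up
Reagents that add atoms: tert‑butyl hydroperoxide, CC(C)(C)OO
Why: Sharpless kinetic resolution in the enantiomeric sense of step 3: with L‑(+)‑DIPT the (R)‑enantiomer of 18 should react fast and give the erythro epoxy alcohol with an (S)‑carbinol and an (R)‑oxirane carbon, the two centres that become benzofuran C2 and C3 after two inversions; any minor enantiomer carried forward becomes a separable diastereomer once joined to 15.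

Step 14
Reactants: 15 2‑bromo‑4‑{(1R,2S,5R,6S)‑6‑[3,5‑dimethoxy‑4‑(triisopropylsilyloxy)phenyl]‑3,7‑dioxabicyclo[3.3.0]octan‑2‑yl}‑6‑methoxyphenol; 19 (S)‑[3‑methoxy‑4‑(triisopropylsilyloxy)phenyl][(2R)‑oxiran‑2‑yl]methanol
Product: 20 (1R,2S,5R,6S)‑2‑[3‑bromo‑5‑methoxy‑4‑{(R)‑[3‑methoxy‑4‑(triisopropylsilyloxy)phenyl][(2R)‑oxiran‑2‑yl]methoxy}phenyl]‑6‑[3,5‑dimethoxy‑4‑(triisopropylsilyloxy)phenyl]‑3,7‑dioxabicyclo[3.3.0]octane
Conditions: PPh3, DIAD, toluene, 0 °C → rt
Reagents that add atoms: none
Why: Mitsunobu etherification: the bromophenol is acidic enough to protonate the betaine, and its phenoxide displaces the oxyphosphonium group with inversion, turning the (S)‑carbinol into the (R)‑configured aryl ether carbon that becomes benzofuran C2; the non‑polar solvent and the electron‑withdrawing oxirane neighbour work against ionisation of the benzylic centre.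

Step 15
Reactants: 20 (1R,2S,5R,6S)‑2‑[3‑bromo‑5‑methoxy‑4‑{(R)‑[3‑methoxy‑4‑(triisopropylsilyloxy)phenyl][(2R)‑oxiran‑2‑yl]methoxy}phenyl]‑6‑[3,5‑dimethoxy‑4‑(triisopropylsilyloxy)phenyl]‑3,7‑dioxabicyclo[3.3.0]octane
Product: 22 [(2S,3S)‑5‑{(1R,2S,5R,6S)‑6‑[3,5‑dimethoxy‑4‑(triisopropylsilyloxy)phenyl]‑3,7‑dioxabicyclo[3.3.0]octan‑2‑yl}‑7‑methoxy‑2‑[3‑methoxy‑4‑(triisopropylsilyloxy)phenyl]‑2,3‑dihydro‑1‑benzofuran‑3‑yl]methanol, via aryllithium 21 (not isolated)
Conditions: t‑BuLi (2.1 equiv), THF, −78 °C → −20 °C; aq NH4Cl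
Reagents that add atoms: none
Why: Parham‑type cyclisation: bromine–lithium exchange with t‑BuLi outruns deprotonation, and aryllithium 21 opens the oxirane at its internal carbon in a 5‑exo‑tet mode, the 6‑endo attack at the CH2 terminus being geometrically disfavoured; the opening inverts that carbon, so the (R)‑oxirane carbon becomes C3 (S) with the hydroxymethyl group cis to the C2 aryl group, while C2 is untouched.

Step 16
Reactants: 22 [(2S,3S)‑5‑{(1R,2S,5R,6S)‑6‑[3,5‑dimethoxy‑4‑(triisopropylsilyloxy)phenyl]‑3,7‑dioxabicyclo[3.3.0]octan‑2‑yl}‑7‑methoxy‑2‑[3‑methoxy‑4‑(triisopropylsilyloxy)phenyl]‑2,3‑dihydro‑1‑benzofuran‑3‑yl]methanol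
Product: 23 (2S,3S)‑2‑(4‑hydroxy‑3‑methoxyphenyl)‑5‑[(1R,2S,5R,6S)‑6‑(4‑hydroxy‑3,5‑dimethoxyphenyl)‑3,7‑dioxabicyclo[3.3.0]octan‑2‑yl]‑3‑(hydroxymethyl)‑7‑methoxy‑2,3‑dihydro‑1‑benzofuran (target)
Conditions: Bu4NF, AcOH (1:1), THF, 0 °C → rt
Reagents that add atoms: none
Why: Fluoride cleaves both aryl triisopropylsilyl ethers; acetic acid keeps the liberated phenols protonated, which prevents quinone methide opening of the benzylic aryl ether (the path that would scramble benzofuran C2) and limits air oxidation.

## Compound list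

1 | 5‑bromovanillin | COc1cc(C=O)cc(Br)c1O | starting material
2 | 3‑bromo‑4‑(tert‑butyldimethylsilyloxy)‑5‑methoxybenzaldehyde | COc1cc(C=O)cc(Br)c1O[Si](C)(C)C(C)(C)C | intermediate
3 | vinylmagnesium bromide | C=C[Mg]Br | starting material
4 | rac‑1‑[3‑bromo‑4‑(tert‑butyldimethylsilyloxy)‑5‑methoxyphenyl]prop‑2‑en‑1‑ol | COc1cc(C(O)C=C)cc(Br)c1O[Si](C)(C)C(C)(C)C | intermediate
5 | (R)‑[3‑bromo‑4‑(tert‑butyldimethylsilyloxy)‑5‑methoxyphenyl][(2S)‑oxiran‑2‑yl]methanol | COc1cc([C@@H](O)[C@@H]2CO2)cc(Br)c1O[Si](C)(C)C(C)(C)C | intermediate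
6 | sinapic acid | COc1cc(/C=C/C(=O)O)cc(OC)c1O | starting material
7 | methyl (E)‑3‑(4‑hydroxy‑3,5‑dimethoxyphenyl)prop‑2‑enoate | COC(=O)/C=C/c1cc(OC)c(O)c(OC)c1 | intermediate
8 | methyl (E)‑3‑[3,5‑dimethoxy‑4‑(triisopropylsilyloxy)phenyl]prop‑2‑enoate | COC(=O)/C=C/c1cc(OC)c(O[Si](C(C)C)(C(C)C)C(C)C)c(OC)c1 | intermediate
9 | (E)‑3‑[3,5‑dimethoxy‑4‑(triisopropylsilyloxy)phenyl]prop‑2‑en‑1‑ol | OC/C=C/c1cc(OC)c(O[Si](C(C)C)(C(C)C)C(C)C)c(OC)c1 | intermediate
10 | (E)‑3‑[3,5‑dimethoxy‑4‑(triisopropylsilyloxy)phenyl]prop‑2‑enyl bromide | BrC/C=C/c1cc(OC)c(O[Si](C(C)C)(C(C)C)C(C)C)c(OC)c1 | intermediate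
11 | epoxy sinapyl ether (key‑step precursor) | COc1cc([C@@H](OC/C=C/c2cc(OC)c(O[Si](C(C)C)(C(C)C)C(C)C)c(OC)c2)[C@@H]2CO2)cc(Br)c1O[Si](C)(C)C(C)(C)C | intermediate
12 | bis‑titanated tetrahydrofuran (tetravalent titanium on C6 and on O7; C6 unassigned; not isolated) | COc1cc([C@H]2OC[C@H](C([Ti](Cl)(C3C=CC=C3)C3C=CC=C3)c3cc(OC)c(O[Si](C(C)C)(C(C)C)C(C)C)c(OC)c3)[C@@H]2CO[Ti](Cl)(C3C=CC=C3)C3C=CC=C3)cc(Br)c1O[Si](C)(C)C(C)(C)C | intermediate
13 | benzylic iodide titanium alkoxide (C6 unassigned; not isolated) | COc1cc([C@H]2OC[C@H](C(I)c3cc(OC)c(O[Si](C(C)C)(C(C)C)C(C)C)c(OC)c3)[C@@H]2CO[Ti](Cl)(C3C=CC=C3)C3C=CC=C3)cc(Br)c1O[Si](C)(C)C(C)(C)C | intermediate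
14 | exo,exo furofuran (key‑step product) | COc1cc([C@H]2OC[C@H]3[C@@H]2CO[C@@H]3c2cc(OC)c(O[Si](C(C)C)(C(C)C)C(C)C)c(OC)c2)cc(Br)c1O[Si](C)(C)C(C)(C)C | intermediate
15 | furofuran bromophenol | COc1cc([C@H]2OC[C@H]3[C@@H]2CO[C@@H]3c2cc(OC)c(O[Si](C(C)C)(C(C)C)C(C)C)c(OC)c2)cc(Br)c1O | intermediate
16 | vanillin | COc1cc(C=O)ccc1O | starting material
17 | 3‑methoxy‑4‑(triisopropylsilyloxy)benzaldehyde | COc1cc(C=O)ccc1O[Si](C(C)C)(C(C)C)C(C)C | intermediate
18 | rac‑1‑[3‑methoxy‑4‑(triisopropylsilyloxy)phenyl]prop‑2‑en‑1‑ol | COc1cc(C(O)C=C)ccc1O[Si](C(C)C)(C(C)C)C(C)C | intermediate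
19 | (S)‑[3‑methoxy‑4‑(triisopropylsilyloxy)phenyl][(2R)‑oxiran‑2‑yl]methanol | COc1cc([C@H](O)[C@H]2CO2)ccc1O[Si](C(C)C)(C(C)C)C(C)C | intermediate
20 | aryl ether epoxide | COc1cc([C@H]2OC[C@H]3[C@@H]2CO[C@@H]3c2cc(OC)c(O[Si](C(C)C)(C(C)C)C(C)C)c(OC)c2)cc(Br)c1O[C@H](c1ccc(O[Si](C(C)C)(C(C)C)C(C)C)c(OC)c1)[C@H]1CO1 | intermediate
21 | aryllithium from 20 (not isolated) | COc1cc([C@H]2OC[C@H]3[C@@H]2CO[C@@H]3c2cc(OC)c(O[Si](C(C)C)(C(C)C)C(C)C)c(OC)c2)cc([Li])c1O[C@H](c1ccc(O[Si](C(C)C)(C(C)C)C(C)C)c(OC)c1)[C@H]1CO1 | intermediate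
22 | bis‑silylated cis‑dihydrobenzofuran alcohol | COc1cc([C@H]2Oc3c(OC)cc([C@H]4OC[C@H]5[C@@H]4CO[C@@H]5c4cc(OC)c(O[Si](C(C)C)(C(C)C)C(C)C)c(OC)c4)cc3[C@H]2CO)ccc1O[Si](C(C)C)(C(C)C)C(C)C | intermediate
23 | CNP0126146.1 | COc1cc([C@H]2Oc3c(OC)cc([C@H]4OC[C@H]5[C@@H]4CO[C@@H]5c4cc(OC)c(O)c(OC)c4)cc3[C@H]2CO)ccc1O | target

## Step count and least certain steps

Total: 16 steps. Longest linear sequence: 10 steps (6 → 7 → 8 → 9 → 10 → 11 → 14 → 15 → 20 → 22 → 23; steps 4–10 and 14–16).

**Step 9 (key step).** Three things can go wrong. The C1 radical may be reduced by a second titanium before it cyclises, which is followed by β‑elimination and loss of the oxirane oxygen. The cis preference at C1/C5 may be incomplete, and the trans tetrahydrofuran cannot close ring B. The iodine‑mediated closure may show poor facial selectivity at C6 or be outrun by elimination of the benzylic iodide. Slow inverse addition addresses the first; the second and third are inherent.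
Fallback: from 11 the same radical cyclisation is run with excess Cp2TiCl and no iodine and is quenched with aq NH4Cl, which gives the monocyclic alcohol {(2S,3R,4R)‑2‑[3‑bromo‑4‑(tert‑butyldimethylsilyloxy)‑5‑methoxyphenyl]‑4‑[3,5‑dimethoxy‑4‑(triisopropylsilyloxy)benzyl]tetrahydrofuran‑3‑yl}methanol F1. DDQ in CH2Cl2 over NaHCO3 then abstracts hydride from the benzylic CH2 of the most electron‑rich ring. The resulting cation is captured by the primary alcohol from the convex face, and the sequence comes back at 14. Ring B is then closed by oxidative C–H etherification and not by iodide displacement.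

**Step 8.** The silver‑assisted ionisation of 10 may lead to capture at the benzylic terminus (branched ether) or to self‑condensation of the electron‑rich cinnamyl cation, while the hindered secondary alcohol of 5 reacts slowly.
Fallback: from 5, Ag2O and allyl bromide give the allyl ether (2S)‑2‑{(R)‑(allyloxy)[3‑bromo‑4‑(tert‑butyldimethylsilyloxy)‑5‑methoxyphenyl]methyl}oxirane F2. Separately, 6 is decarboxylated (Et3N, DMF, 120 °C) to 2,6‑dimethoxy‑4‑vinylphenol F3 and silylated (TIPSOTf, 2,6‑lutidine) to triisopropyl(2,6‑dimethoxy‑4‑vinylphenoxy)silane F4. Cross‑metathesis of F2 with excess F4 (second‑generation Grubbs catalyst, CH2Cl2, 40 °C) forms the E‑cinnamyl ether and comes back at 11. The unstable bromide 10 is then not needed.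

**Step 14.** The oxyphosphonium intermediate sits on a benzylic carbon para to a silyloxy group, so partial ionisation and loss of stereochemical integrity at the future benzofuran C2 is the main danger. The phenol, flanked by bromine and methoxy, is also a slow nucleophile.
Fallback: from 17 and 15.
- Horner–Wadsworth–Emmons reaction of 17 with triethyl phosphonoacetate gives ethyl (E)‑3‑[3‑methoxy‑4‑(triisopropylsilyloxy)phenyl]prop‑2‑enoate F5.
- i‑Bu2AlH reduces it to (E)‑3‑[3‑methoxy‑4‑(triisopropylsilyloxy)phenyl]prop‑2‑en‑1‑ol F6.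
- Sharpless epoxidation with L‑(+)‑diethyl tartrate gives [(2S,3S)‑3‑[3‑methoxy‑4‑(triisopropylsilyloxy)phenyl]oxiran‑2‑yl]methanol F7.
- The sodium phenoxide of 15 (NaH, DMF, 60 °C) opens F7 at the benzylic carbon with inversion, the regiochemistry established for aryloxides and 3‑aryloxiranemethanols, giving the (2S,3R)‑3‑aryl‑3‑aryloxypropane‑1,2‑diol F8.
- Selective primary acetylation (AcCl, 2,4,6‑collidine, −78 °C) gives the monoacetate F9, and MsCl with Et3N gives the acetate mesylate F10.
- K2CO3 in MeOH removes the acetate, and the primary alkoxide displaces the mesylate with inversion, which comes back at 20.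
The ether bond is then made by SN2 opening of an epoxide instead of by activating the benzylic alcohol.

**Step 15.** The aryllithium may transfer its charge to the acidic benzylic C–H on the ether carbon, which would be followed by β‑elimination with opening of the oxirane. Some 6‑endo opening to a chromanol is also possible.
Fallback: from 15. The (R)‑enantiomer of 18, (R)‑1‑[3‑methoxy‑4‑(triisopropylsilyloxy)phenyl]prop‑2‑en‑1‑ol F11, is recovered from a resolution of 18 run past half conversion with D‑(−)‑DIPT. Mitsunobu coupling with 15 (inversion) gives the (S)‑aryl 1‑arylallyl ether F12. An intramolecular Heck reaction (Pd(OAc)2, PPh3, Ag2CO3, MeCN, 80 °C; the silver salt suppresses alkene migration) gives the 3‑methylene‑2,3‑dihydrobenzofuran F13. Hydroboration with 9‑BBN and oxidation with NaBO3·4H2O adds hydrogen to C3 from the face away from the C2 aryl group, so the hydroxymethyl group ends up cis, and the sequence comes back at 22. The ring is then closed by zerovalent palladium instead of an organolithium.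

**Step 3 (the same holds for step 13).** Titanium‑mediated epoxidation of a monosubstituted vinyl group is slow, so the rate difference between the enantiomers may be too small for a highly enriched epoxy alcohol at partial conversion. The Lewis acid may also open the electron‑rich benzylic epoxy alcohol.
Fallback: from 4. Acylation with vinyl acetate and immobilised Candida antarctica lipase B should esterify the (R)‑enantiomer to (R)‑1‑[3‑bromo‑4‑(tert‑butyldimethylsilyloxy)‑5‑methoxyphenyl]prop‑2‑enyl acetate F15 and leave (S)‑1‑[3‑bromo‑4‑(tert‑butyldimethylsilyloxy)‑5‑methoxyphenyl]prop‑2‑en‑1‑ol F14. The enantiopure F14 is then epoxidised to full conversion in the matched sense (Ti(OiPr)4, D‑(−)‑DIPT, TBHP), which comes back at 5. For step 13 the acetate enantiomer of 18 would be hydrolysed and epoxidised with L‑(+)‑DIPT.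

## Further compounds

F1 | step 9 | {(2S,3R,4R)‑2‑[3‑bromo‑4‑(tert‑butyldimethylsilyloxy)‑5‑methoxyphenyl]‑4‑[3,5‑dimethoxy‑4‑(triisopropylsilyloxy)benzyl]tetrahydrofuran‑3‑yl}methanol | COc1cc([C@H]2OC[C@H](Cc3cc(OC)c(O[Si](C(C)C)(C(C)C)C(C)C)c(OC)c3)[C@@H]2CO)cc(Br)c1O[Si](C)(C)C(C)(C)C
F2 | step 8 | (2S)‑2‑{(R)‑(allyloxy)[3‑bromo‑4‑(tert‑butyldimethylsilyloxy)‑5‑methoxyphenyl]methyl}oxirane | COc1cc([C@@H](OCC=C)[C@@H]2CO2)cc(Br)c1O[Si](C)(C)C(C)(C)C
F3 | step 8 | 2,6‑dimethoxy‑4‑vinylphenol | C=Cc1cc(OC)c(O)c(OC)c1
F4 | step 8 | triisopropyl(2,6‑dimethoxy‑4‑vinylphenoxy)silane | C=Cc1cc(OC)c(O[Si](C(C)C)(C(C)C)C(C)C)c(OC)c1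
F5 | step 14 | ethyl (E)‑3‑[3‑methoxy‑4‑(triisopropylsilyloxy)phenyl]prop‑2‑enoate | CCOC(=O)/C=C/c1ccc(O[Si](C(C)C)(C(C)C)C(C)C)c(OC)c1
F6 | step 14 | (E)‑3‑[3‑methoxy‑4‑(triisopropylsilyloxy)phenyl]prop‑2‑en‑1‑ol | OC/C=C/c1ccc(O[Si](C(C)C)(C(C)C)C(C)C)c(OC)c1
F7 | step 14 | [(2S,3S)‑3‑[3‑methoxy‑4‑(triisopropylsilyloxy)phenyl]oxiran‑2‑yl]methanol | OC[C@@H]1O[C@H]1c1ccc(O[Si](C(C)C)(C(C)C)C(C)C)c(OC)c1
F8 | step 14 | (2S,3R)‑3‑aryl‑3‑aryloxypropane‑1,2‑diol from 15 and F7 | COc1cc([C@H]2OC[C@H]3[C@@H]2CO[C@@H]3c2cc(OC)c(O[Si](C(C)C)(C(C)C)C(C)C)c(OC)c2)cc(Br)c1O[C@H](c1ccc(O[Si](C(C)C)(C(C)C)C(C)C)c(OC)c1)[C@@H](O)CO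
F9 | step 14 | primary monoacetate of F8 | COc1cc([C@H]2OC[C@H]3[C@@H]2CO[C@@H]3c2cc(OC)c(O[Si](C(C)C)(C(C)C)C(C)C)c(OC)c2)cc(Br)c1O[C@H](c1ccc(O[Si](C(C)C)(C(C)C)C(C)C)c(OC)c1)[C@@H](O)COC(C)=O
F10 | step 14 | primary acetate secondary mesylate of F8 | COc1cc([C@H]2OC[C@H]3[C@@H]2CO[C@@H]3c2cc(OC)c(O[Si](C(C)C)(C(C)C)C(C)C)c(OC)c2)cc(Br)c1O[C@H](c1ccc(O[Si](C(C)C)(C(C)C)C(C)C)c(OC)c1)[C@@H](OS(C)(=O)=O)COC(C)=O
F11 | step 15 | (R)‑1‑[3‑methoxy‑4‑(triisopropylsilyloxy)phenyl]prop‑2‑en‑1‑ol | COc1cc([C@H](O)C=C)ccc1O[Si](C(C)C)(C(C)C)C(C)C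
F12 | step 15 | (S)‑aryl 1‑arylallyl ether from 15 and F11 | COc1cc([C@H]2OC[C@H]3[C@@H]2CO[C@@H]3c2cc(OC)c(O[Si](C(C)C)(C(C)C)C(C)C)c(OC)c2)cc(Br)c1O[C@H](c1ccc(O[Si](C(C)C)(C(C)C)C(C)C)c(OC)c1)C=C
F13 | step 15 | 3‑methylene‑2,3‑dihydrobenzofuran from F12 | COc1cc([C@H]2Oc3c(OC)cc([C@H]4OC[C@H]5[C@@H]4CO[C@@H]5c4cc(OC)c(O[Si](C(C)C)(C(C)C)C(C)C)c(OC)c4)cc3C2=C)ccc1O[Si](C(C)C)(C(C)C)C(C)C
F14 | step 3 | (S)‑1‑[3‑bromo‑4‑(tert‑butyldimethylsilyloxy)‑5‑methoxyphenyl]prop‑2‑en‑1‑ol | COc1cc([C@@H](O)C=C)cc(Br)c1O[Si](C)(C)C(C)(C)C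
F15 | step 3 | (R)‑1‑[3‑bromo‑4‑(tert‑butyldimethylsilyloxy)‑5‑methoxyphenyl]prop‑2‑enyl acetate | COc1cc([C@H](OC(C)=O)C=C)cc(Br)c1O[Si](C)(C)C(C)(C)C
A1 | alternative 1 | cis‑dihydrobenzofuran C7 boronate carrying the furofuran at C5 | COc1cc([C@H]2Oc3c(B6OC(C)(C)C(C)(C)O6)cc([C@H]4OC[C@H]5[C@@H]4CO[C@@H]5c4cc(OC)c(O[Si](C)(C)C(C)(C)C)c(OC)c4)cc3[C@H]2CO[Si](C)(C)C(C)(C)C)ccc1O[Si](C)(C)C(C)(C)C
A2 | alternative 1 | diyne: borylated alkynyl ether of the guaiacyl propargylic carbinol | COc1cc([C@@H](OC#CB2OC(C)(C)C(C)(C)O2)[C@@H](C#C)CO[Si](C)(C)C(C)(C)C)ccc1O[Si](C)(C)C(C)(C)C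
A3 | alternative 1 | 2‑ethynyl‑6‑aryl furofuran | C#C[C@H]1OC[C@H]2[C@@H]1CO[C@@H]2c1cc(OC)c(O[Si](C)(C)C(C)(C)C)c(OC)c1
A4 | alternative 2 | trans‑disubstituted menthyloxy lactone carrying both aryl carbons | O=C1O[C@@H](O[C@@H]2C[C@H](C)CC[C@H]2C(C)C)[C@H](C3(c4cc(OC)c(O[Si](C(C)C)(C(C)C)C(C)C)c(OC)c4)SCCCS3)[C@H]1[C@H](O)c1cc(OC)c(OCOC)c(Br)c1
A5 | alternative 2 | (5R)‑5‑menthyloxy‑2(5H)‑furanone | O=C1O[C@@H](O[C@@H]2C[C@H](C)CC[C@H]2C(C)C)C=C1
A6 | alternative 2 | 2‑[3,5‑dimethoxy‑4‑(triisopropylsilyloxy)phenyl]‑1,3‑dithiane | COc1cc(C2SCCCS2)cc(OC)c1O[Si](C(C)C)(C(C)C)C(C)C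
A7 | alternative 2 | 3‑bromo‑5‑methoxy‑4‑(methoxymethoxy)benzaldehyde | COCOc1c(Br)cc(C=O)cc1OC
A8 | alternative 3 | cis‑2‑aryl‑2,3‑dihydrobenzofuran‑3‑carboxylate | COc1cc([C@H]2Oc3c(OC)cc([C@H]4OC[C@H]5[C@@H]4CO[C@@H]5c4cc(OC)c(O[Si](C)(C)C(C)(C)C)c(OC)c4)cc3[C@H]2C(=O)OC)ccc1O[Si](C)(C)C(C)(C)C
A9 | alternative 3 | aryldiazoacetate with ortho guaiacylmethyl ether | COC(=O)C(=[N+]=[N-])c1cc([C@H]2OC[C@H]3[C@@H]2CO[C@@H]3c2cc(OC)c(O[Si](C)(C)C(C)(C)C)c(OC)c2)cc(OC)c1OCc1ccc(O[Si](C)(C)C(C)(C)C)c(OC)c1
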